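By 60 min the north-east run, charged with twice the substrate of the east run, shows a smaller share of its charge as target than the east run does.

| setting | east | south | north-east | south-east |
|---|---|---|---|---|
| substrate | 0.120 M | 0.120 M | 0.240 M | 0.420 M |
| free catalyst | 0.00960 M | 0.00960 M | 0.00960 M | 0.00960 M |
| target |  | 0.0360 M |  |  |
| time |  |  |  | 60 min |

| run | time / min | [target] / M |
|---|---|---|
| east run | 2.7 | 0.0168 |
| east run | 8.1 | 0.0419 |
| east run | 15 | 0.0710 |
| east run | 25 | 0.0911 |
| east run | 35 | 0.0999 |
| east run | 47 | 0.1013 |
| east run | 60 | 0.1040 |
| south run | 2.7 | 0.0537 |
| south run | 8.1 | 0.0913 |
| south run | 15 | 0.1147 |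
| south run | 25 | 0.1300 |
| south run | 35 | 0.1372 |
| south run | 47 | 0.1396 |
| south run | 60 | 0.1444 |
| north-east run | 2.7 | 0.0225 |
| north-east run | 8.1 | 0.0659 |
| north-east run | 15 | 0.1205 |
| north-east run | 25 | 0.1622 |
| north-east run | 35 | 0.1733 |
| north-east run | 47 | 0.1778 |
| north-east run | 60 | 0.1843 |

(scatter of a reading: 0.002 M)

* reaction order in [substrate] at the outset, round the charge of the east run, defined at two percent of the substrate turned into target (one fixed amount of target, the same in the runs compared)
* target in the south-east run at 60 min, as a share of the substrate charged

- Overall: substrate -> target, with free catalyst as catalyst.
- Constant volume, constant temperature.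
- Readings of a species count what is bound in complexes too.
- An order is taken over about fifteen percent of the charge, up and down.

We follow one molecule of substrate and ask its chance at the fork, the selectivity for target. We read its complement from the missing share: the part of a charge not found as newly made target at the last reading. We read 13.3% in the east run and 23.2% in the north-east run. The loss exponent, the power of the charge that the missing share follows at 0.00960 M of free catalyst with no target charged, therefore reads 0.800. Carried to the south-east charge of 0.420 M, it gives a missing share of 36.3%, so our own reckoning puts target at 63.7% of the charge at 60 min.

The forecast gives an order of 0.5 (range 0.25 to 0.8) and target at 62% (52% to 72%), a little below our figure. Its grounds differ from ours: “Catalyst activity seems to hold for about 12 min”, then falls.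

The simulation gives an order of 0.48 and 61.8% in the south-east run, both within the forecast's margins. The missing share there is 38.2%.

    free catalyst + substrate ⇌ catalyst-substrate complex, settled at all times (13.10 M⁻¹)
    catalyst-substrate complex + substrate ⇌ doubly bound catalyst, settled at all times (41.40 M⁻¹)
    doubly bound catalyst → target + catalyst-substrate complex (0.8520 min⁻¹)
    2 substrate → homo dimer (0.09960 M⁻¹ min⁻¹)
    substrate + target → 2 target (0.3708 M⁻¹ min⁻¹)

The main reason for that share is the loss of substrate to the homo dimer: with this loss taken away, target in the south-east run at 60 min goes from 61.8% to >99.9%. The south-east figure gives a loss exponent of 0.840, against our 0.800. The south run has the substrate charge of the east run but also 0.0360 M of target, so the exponent does not cover it: its readings show a missing share of 9.67%, less than in the east run, and target formed there at 1.2 times the east rate at the same amount made.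

The data were computed with made-up constants, noise included.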